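Per hour is the unit to hold on to: below, every rate is a share of the charged starting material made per hour, and every amount is a share of that charge, the conversion you are used to. Autumn repeats the winter charge and is read later than the last winter row.

| flask | starting material | free catalyst | time |
|---|---|---|---|
| winter | 0.300 M | 6.00 × 10⁻⁴ M |  |
| noon | 0.120 M | 6.00 × 10⁻⁴ M |  |
| dusk | 0.300 M | 9.00 × 10⁻⁴ M |  |
| autumn | 0.300 M | 6.00 × 10⁻⁴ M | 8.5 h |

- Overall: starting material -> product, with free catalyst as catalyst.
- Constant volume, constant temperature.
- The analysis sees a species whether free or bound.
- An order is taken over about fifteen percent of the charge, up and down.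

- how the opening rate goes with [free catalyst] round the charge of the winter run: the exponent of the rate at two percent of starting material gone to product
- how the opening rate goes with [starting material] round the charge of the winter run: the exponent of the rate at two percent of starting material gone to product (one fixed amount of product, the same in the runs compared)
- product in the autumn run at 8.5 h, as a share of the starting material charged

| run | time / h | [product] / M |
|---|---|---|
| winter run | 0.12 | 0.0146 |
| winter run | 0.37 | 0.0473 |
| winter run | 0.71 | 0.0697 |
| winter run | 1.1 | 0.0880 |
| winter run | 1.6 | 0.1028 |
| winter run | 2.1 | 0.1143 |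
| winter run | 2.7 | 0.1181 |
| winter run | 3.4 | 0.1206 |
| noon run | 0.12 | 0.0037 |
| noon run | 0.37 | 0.0080 |
| noon run | 0.71 | 0.0168 |
| noon run | 1.1 | 0.0222 |
| noon run | 1.6 | 0.0246 |
| noon run | 2.1 | 0.0248 |
| noon run | 2.7 | 0.0312 |
| noon run | 3.4 | 0.0302 |
| dusk run | 0.12 | 0.0323 |
| dusk run | 0.37 | 0.0731 |
| dusk run | 0.71 | 0.1079 |
| dusk run | 1.1 | 0.1347 |
| dusk run | 1.6 | 0.1462 |
| dusk run | 2.1 | 0.1539 |
| dusk run | 2.7 | 0.1568 |
| dusk run | 3.4 | 0.1615 |

(scatter of a reading: 0.002 M)

Read the winter table down its rows. From 0.71 h to 1.6 h the product climbs at 0.124 /h, and from 1.6 h to 3.4 h at 0.0330 /h, which is slower. The centres of these windows lie 1.34 h apart.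

My own reckoning starts there. Call the fade the natural logarithm of the ratio of those rates divided by that gap, an apparent first-order decay constant of the rate: 0.985 /h. It is a reading and carries the readings' scatter.

If the rate keeps fading at that pace, what is still to come after a given moment is the rate then divided by the fade. At the last winter row, 3.4 h, the reading stands at 40.2 %. The rate carried forward to that row is 0.0136 /h, so the tail is 1.38 %. That is hardly any of what already stands, though twice the scatter of one reading.

Since the tail is so much smaller than the reading, the autumn question is nearly a reading. I reckon 41.6 % at 8.5 h. The fade says nothing about the two orders.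

The forecast gave 1.6 for the catalyst order, 1.6 for the starting-material order and 42 % for autumn, judging that “the catalyst is probably dying rather than the reaction equilibrating”. Its autumn figure and mine differ by less than the scatter of one reading.

The simulation gives 1.6 for the catalyst order, 1.4 for the starting-material order and 41.7 % for autumn, from these steps:

    free catalyst + starting material ⇌ catalyst-substrate complex, settled at all times (0.4140 /M)
    catalyst-substrate complex + starting material ⇌ doubly bound catalyst, settled at all times (11.90 /M)
    doubly bound catalyst → product + catalyst-substrate complex (1404 /h)
    free catalyst + impurity → spent catalyst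
    starting material → decomposed substrate (0.3816 /h)

The fit with the true steps gives 41.6 % for autumn, and the fit in which the loaded catalyst dies gives 43.4 %. The last window of the dusk run, from 1.6 h to 3.4 h, reads 0.0283 /h. Borrowing the winter fade of 0.985 /h for that rate, the estimated dusk tail comes to 1.19 %, and added to the last dusk reading of 53.8 % it gives an estimate of 55.0 % of the dusk charge.

The data come from a simulation for substances that don't exist; the scatter is artificial.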